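All runs are simulated on assumed constants, and the scatter is random.

| setting | ochre | red | blue | flask |
|---|---|---|---|---|
| left-handed substrate | 41 mM | 41 mM | 41 mM | 41 mM |
| right-handed substrate | 41 mM | 41 mM | 41 mM | 41 mM |
| reagent | 41 mM (fed, over 40 s) | 41 mM (fed, over 40 s) | 82 mM (fed, over 40 s) | 41.0 mM (fed, over 40 s) |
| free catalyst | 8.2 mM | 8.2 mM | 8.2 mM | 8.2 mM |
| impurity | 1.2 mM | 1.9 mM | 2.5 mM | 2.5 mM |
| remark | run made earlier | run made earlier | run made earlier |  |
| time |  |  |  | 25 min |

| run | time / min | left-handed substrate / % | left-handed product / % | right-handed substrate / % |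
|---|---|---|---|---|
| ochre | 0.833 | 39.5 | 8.7 | 46.5 |
| ochre | 2.50 | 32.7 | 15.5 | 44.8 |
| ochre | 4.00 | 31.0 | 16.4 | 43.9 |
| ochre | 6.00 | 31.1 | 17.6 | 44.2 |
| ochre | 10.0 | 30.1 | 17.8 | 44.2 |
| ochre | 12.0 | 30.5 | 17.6 | 44.7 |
| ochre | 15.0 | 30.2 | 18.0 | 44.1 |
| red | 1.33 | 36.6 | 11.1 | 45.9 |
| red | 2.00 | 34.7 | 13.3 | 45.1 |
| red | 3.00 | 33.0 | 15.3 | 45.3 |
| red | 4.00 | 32.3 | 16.2 | 43.9 |
| red | 6.00 | 31.2 | 16.4 | 44.4 |
| red | 10.0 | 31.4 | 16.4 | 44.6 |
| red | 15.0 | 31.0 | 17.3 | 44.0 |
| blue | 3.00 | 28.7 | 19.8 | 43.4 |
| blue | 6.00 | 27.2 | 21.2 | 42.9 |
| blue | 10.0 | 26.6 | 21.6 | 42.6 |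
| blue | 12.0 | 26.1 | 22.4 | 43.0 |
| blue | 15.0 | 26.2 | 22.8 | 42.6 |

(readings scatter by 0.3 percentage points)

- free catalyst is single-handed; left-handed substrate and right-handed substrate are mirror images of each other, charged as a racemate, each of them at the stated concentration

- how much of the left-handed substrate and right-handed substrate together has reacted by 25 min
- how much left-handed product there is at 25 min, in percent of the left-handed substrate and right-handed substrate together charged
- how much right-handed substrate there is at 25 min, in percent of the left-handed substrate and right-handed substrate together charged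

- Late in the ochre run left-handed product reads 17.6% at 12.0 min and 18.0% at 15.0 min, against a scatter of 0.3 percentage points, which reads as a plateau in that run. So the new flask at 25 min can be read as a plateau.
- In the first instants, reagent enters over 40 s while 8.2 mM of free catalyst meets 2.5 mM of impurity. The impurity is less than the left-handed substrate, but its charge comes to 30.5% of the catalyst charge. The likely reading is that it takes catalyst, one for one.
- On that reading, free catalyst charged minus impurity charged comes to 5.70 mM in the new flask. This live catalyst is 69.5% of the catalyst charged.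
- In the middle, by 4.00 min, the ochre curve has bent over. By its last reading the two substrates have lost 21.1 mM, about half of the reagent charged. If one reagent goes per substrate lost, the rest of the reagent is either unused or gone some unseen way.
- At 15.0 min, the blue run, with twice the reagent, reads 22.8% of left-handed product, more than ochre, despite its larger impurity charge. Reagent therefore looks like the limiting reagent.
- Late means of left-handed product are 17.8% for ochre and 16.7% for red. Continuing that fall in step with live catalyst gives 15.8% for the flask.
- The forecast is 24% conversion, 16.2% left-handed product and 44.3% right-handed substrate. Its ground is that added impurity “costs about 0.9 points of conversion, roughly stoichiometric”. Its product is higher than the reckoning here.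
- The flask gives 23.2% conversion, 16.2% left-handed product and 44.7% right-handed substrate, and the forecast held.

    free catalyst + left-handed substrate ⇌ catalyst intermediate A (K = 15.0 L mol⁻¹, k = 418 L mol⁻¹ s⁻¹)
    free catalyst + right-handed substrate ⇌ catalyst intermediate B (K = 7.24 L mol⁻¹, k = 7.60 L mol⁻¹ s⁻¹)
    reagent + catalyst intermediate A → free catalyst + left-handed product (k = 4.13 L mol⁻¹ s⁻¹)
    reagent + catalyst intermediate B → free catalyst + right-handed product (k = 1.90 L mol⁻¹ s⁻¹)
    free catalyst + impurity → spent catalyst (k = 57.4 L mol⁻¹ s⁻¹)
    2 reagent → self-condensation product (k = 0.494 L mol⁻¹ s⁻¹)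

- The flask ends with 70% of its catalyst still able to turn over, beside the 69.5% reckoned from the charges. The same reckoning on the neighbour flask with 3.3 mM of free catalyst leaves 0.800 mM live, 24.2% of its charge. That neighbour holds 75.8% spent catalyst. Its self-condensation product reaches 17.7 mM, more than the 12.1 mM of the flask. Its left-handed product stands at 5.39%.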